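The constants used here come from no measurement; the flask was simulated.

Per second, the coupling partner in this flask loses a share of what is left, and that share is the figure to reckon. Solid substrate dissolves to starting material. Coupling partner meets starting material to give open intermediate and meets fresh partner to give second intermediate. The two intermediates join to target, and second intermediate also pairs with itself to homo product.

    2 second intermediate → homo product (k1 = 1.21 /M/s)
    coupling partner + fresh partner → second intermediate (k2 = 0.626 /M/s)
    starting material + coupling partner → open intermediate (k3 = 4.46 /M/s)
    solid substrate ⇌ starting material, rate k4*(cs4 - [starting material]) while solid is left; crystals form when [starting material] > cs4 (cs4 = 15 mM, k4 = 0.299 /s)
    open intermediate + second intermediate → target (k5 = 2.71 /M/s)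

solid substrate 0.050 M; fresh partner 0.0550 M; coupling partner 0.0650 M; time 25 s

- how much target there is at 25 s, in percent of the solid substrate charged
- the change that raises the amount of target at 25 s, in percent of the solid substrate charged most ("none" if none brings more than 2 percentage points) (west / south-west / south / north-east / none)
- amount of target at 25 s, in percent of the solid substrate charged, after south

- west: doubling the solubility in step 4, all else as stated
- south-west: doubling the amount of coupling partner, all else as stated
- south: doubling the amount of fresh partner, all else as stated
- north-east: doubling the dissolution coefficient of step 4, all else as stated

- for a step with 2 of a species take k times the square, and two of it per event
- given per volume of solution although it is solid: solid substrate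
- at the start none of the solid substrate is in solution
- run time (flask): 25 s

Two chemists dispute this flask. The first looks at the dissolving. Where dissolving matches use by the charged coupling partner, starting material stands at 7.62 mM, about half of its solubility. The level scales with the solubility, so she expects west to win.

The second looks at the coupling partner. Each target costs two of it, one through each intermediate, so the charge allows 65.0 %, and it is the limiting reagent.

My own reckoning serves both. Hold starting material at that level and fresh partner at its charge, and the loss is pseudo-first-order. Each taker's rate constant times its amount gives 0.0344 /s for fresh partner and 0.0340 /s for starting material. Their sum, the drain constant 0.0684 /s, integrates to an exponential, which leaves 18.1 % of the coupling partner at 25 s. In this reckoning a doubled level takes the fresh-partner arm from half of the drain to a third, which shifts the split between the intermediates, though target needs both. My reckoning stops there and gives no figure for target, so I side with the second chemist on direction only.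

The forecast takes the second chemist's side: 19.5 %, best change south-west, and 22 % after south, on the ground that “the coupling partner is the contested reagent”.

The simulation gives 18.1 %, best change south-west, and 20.7 % after south. South-west gains 18 percentage points, against 3.1 points for west and 1.9 points for north-east. Coupling partner left at 25.0 s is 19 %, beside the 18.1 % reckoned from the drain constant.

The neighbour flask has 0.11 M of coupling partner, all else as charged. There the level comes to 5.68 mM and the drain constant to 0.0598 /s, leaving 22.4 % of the coupling partner, while the simulation shows 28 %. Two coupling partners per target allow 110 % of the solid substrate charged, so in that flask the first chemist's solid substrate is the limiting reagent. That flask ends with solid substrate at 0 %, starting material at 9.99 % and target at 31.7 %.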